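(The numbers in the tables are simulated with made-up constants, and the scatter is random.)

The closed, stirred, isothermal vessel came before a short meeting. The flask asked about is the violet run carried on, and the ochre run differs from it in second nucleophile.

in all of them: substrate 0.010 M
- violet: first nucleophile 0.050 M; second nucleophile 0.012 M; protic impurity 0.20 mM; the very flask that is asked about, followed so far
- ochre: first nucleophile 0.050 M; second nucleophile 0.018 M; protic impurity 0.20 mM; run made earlier
- flask: first nucleophile 0.0500 M; second nucleophile 0.0120 M; protic impurity 0.200 mM; time 2.0 h

| run | time / min | target / % | other capture product / % | substrate / % |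
|---|---|---|---|---|
| violet | 5.00 | 55.9 | 35.6 | 0 |
| violet | 10.0 | 56.0 | 34.7 | 1.1 |
| violet | 15.0 | 55.8 | 35.1 | 0 |
| violet | 30.0 | 54.9 | 33.7 | 0 |
| violet | 60.0 | 56.3 | 36.4 | 0.6 |
| ochre | 6.00 | 47.8 | 44.5 | 0 |
| ochre | 12.0 | 47.8 | 45.5 | 0 |
| ochre | 25.0 | 47.2 | 44.7 | 0.4 |
| ochre | 40.0 | 48.3 | 45.3 | 2.3 |
| ochre | 80.0 | 46.6 | 44.1 | 2.6 |

(readings scatter by 1 percentage point)

- the analysis behind the earlier runs scatters by 1 percentage point, standard deviation

1. share of target in target plus other capture product at 1.5 s
2. share of target in target plus other capture product at 2.0 h
3. which of target and other capture product there is more of at 2.0 h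

The analyst reported that target and other capture product each stay flat over time in both runs, within the scatter of 1 percentage point. She gave r, the ratio of target to other capture product pooled over the readings, as 1.59 in violet and 1.06 in ochre.

The kineticist assumed that each other capture product spends one second nucleophile. He took the mean of charge and remainder as the working concentration: 10.2 mM in violet, 15.8 mM in ochre. If r falls inversely with it, r times that mean stays constant, and the readings give 16.3 mM and 16.7 mM. He named their average, 16.5 mM, D×: the crossover concentration, read from these runs, the mean second-nucleophile concentration at which, for this first-nucleophile charge, this reckoning puts the readings of target and other capture product equal, a selectivity factor in concentration units.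

I, taking the minutes, reckoned the flask from r = D×/mean. With second nucleophile taken at its charge at 1.5 s, the share is 57.9%. By 2.0 h the mean 10.2 mM lies below D×, so target leads with a share of 61.7%.

The forecaster, citing “inverse first-order competition”, put the early share at 59% (52% to 63%) and the late share at 61.4% (59.5% to 63%), with target ahead. The first stands above my figure, the second below it.

The simulation gives an early share of 62.8% and a late share of 61.8%, with target ahead at 56.4% against 34.9%, under these steps:

    substrate → intermediate (k = 0.0155 s⁻¹)
    first nucleophile + intermediate → target (k = 118 M⁻¹ s⁻¹)
    second nucleophile + intermediate → other capture product (k = 289 M⁻¹ s⁻¹)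
    target ⇌ isomer of the product (K = 0.154, k = 0.00969 s⁻¹)
    first nucleophile + protic impurity → quenched reagent (k = 9.17 M⁻¹ s⁻¹)

The early share stands 5 points above my reckoning. A neighbouring flask, the same recipe with 0.030 M of second nucleophile, keeps 80.6% of that charge, so its mean is 27.1 mM, above D×. Then r = D×/mean is 0.609, a share of 37.8%. That neighbouring flask ends at a share of 38.5%, with target at 36.3% and other capture product at 58.1%.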